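**Plan**

Locants: C1 lactone C=O, C2 CH2, C3 CH(O2), C4 C(CH3)(O‑lactone), C5 CH2, C6 C(CH3)(chain)(O1); O1–O2 is the peroxide. Enabling feature: on the 1,2‑dioxane ring (O1, O2, C3–C6) the lactone oxygen on C4 and the methyl group on C6 are 1,3‑cis (both axial).
Retrosynthesis: cut C14–C15 to remove the triene. Read C6–CH3 as C6–CH2–CO2H minus CO2, and C4–O as C4–C(=O) plus O (Baeyer–Villiger). One carbonyl carbon (Cx) then ties the two cis groups into a cyclopentanone C4–C5–C6–Cm–Cx. Finally cut O1–C6 and C3–C4 together.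
This leaves a 3‑alkyl‑5‑methylcyclopent‑2‑enone, which is a donor at C4 (α′) and an acceptor at C6 (β). Its partner is the three‑atom unit C3–O2–O1 of a silylperoxycarbenium ion, made by ozonolysis of methyl but‑3‑enoate.
Forward order: bought cyclopentenone ring → 1,2‑dioxane closed across it (bicyclo[3.2.1]) → ring‑expanded bridged δ‑lactone → γ‑lactone by translactonisation → decarboxylation → chain joined by B‑alkyl Suzuki–Miyaura coupling.
Stereochemistry: C4 comes from a chiral counter‑anion in the key step, C6 from C4 through the bridge geometry, and C3 from the chair transition state plus the cis‑lactonisation filter. The Baeyer–Villiger migration retains C4. The E,E,E‑triene comes from (2E,4E)‑hepta‑2,4‑dienal and a Takai olefination.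

Key step: step 5

Assumption: one enantiomer of the acid catalyst is taken to direct attack to the diene face that gives (4S); the sense must be established by experiment.
Names: "peroxylactone" means the bicyclic core of the target (1,2‑dioxane O1–O2–C3–C4–C5–C6 cis‑fused at C3–C4 to the γ‑lactone C1–C2–C3–C4–O), with the locants of the plan.

Step 1
Reactants: 1 8-bromooct-1-ene; 2 3-ethoxycyclopent-2-en-1-one
Product: 4 3-(oct-7-en-1-yl)cyclopent-2-en-1-one, via oct-7-enylmagnesium bromide 3 (not isolated)
Conditions: Mg, THF, rt; 2, 0 °C → rt; 1 M aq. HCl, rt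
Reagents that add atoms: water, O
Why: Grignard 1,2‑addition to a vinylogous ester followed by acid hydrolysis with allylic transposition is the classical 3‑alkoxyenone route to 3‑alkylcycloalkenones and creates no stereocentre.

Step 2
Reactants: 4 3-(oct-7-en-1-yl)cyclopent-2-en-1-one
Product: 5 (±)-5-methyl-3-(oct-7-en-1-yl)cyclopent-2-en-1-one
Conditions: LDA, THF, −78 °C; MeI, −78 → −20 °C
Reagents that add atoms: iodomethane, CI
Why: Kinetic deprotonation of a 3‑alkylcyclopentenone occurs at the α′ CH2 and the cross‑conjugated enolate is C‑methylated (enolate alkylation); the new stereocentre is racemic and is erased in step 3.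

Step 3
Reactants: 5 (±)-5-methyl-3-(oct-7-en-1-yl)cyclopent-2-en-1-one
Product: 6 trimethyl{[2-methyl-4-(oct-7-en-1-yl)cyclopenta-1,4-dien-1-yl]oxy}silane
Conditions: LDA, Me3SiCl (internal quench), THF, −78 °C; pentane, filtration, kept cold and used at once
Reagents that add atoms: chlorotrimethylsilane, C[Si](C)(C)Cl
Why: A second kinetic α′ deprotonation with O‑silylation (silyl enol ether formation) should give the flat, achiral 2‑silyloxydiene, which is handled cold because silyloxycyclopentadienes undergo 1,5‑hydrogen shift and dimerise on standing.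

Step 4
Reactants: 7 methyl but-3-enoate
Product: 9 methyl 3-methoxy-3-[(triethylsilyl)peroxy]propanoate, via methyl 3-hydroperoxy-3-methoxypropanoate 8 (not isolated)
Conditions: O3, CH2Cl2–MeOH, −78 °C; N2 purge, cold concentration; Et3SiCl, imidazole, DMF, 0 °C
Reagents that add atoms: ozone, [O-][O+]=O; methanol, CO; chlorotriethylsilane, CC[Si](Cl)(CC)CC
Why: Ozonolysis of a terminal alkene in methanol traps the carbonyl oxide as the α‑methoxy hydroperoxide, and O‑silylation of such hydroperoxides is routine; the acetal carbon is racemic and becomes planar in step 5.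

Step 5
Reactants: 6 trimethyl{[2-methyl-4-(oct-7-en-1-yl)cyclopenta-1,4-dien-1-yl]oxy}silane; 9 methyl 3-methoxy-3-[(triethylsilyl)peroxy]propanoate
Product: 11 methyl 2-[(1S,4S,5S)-5-methyl-1-(oct-7-en-1-yl)-6-oxo-2,3-dioxabicyclo[3.2.1]octan-4-yl]acetate, via silyl enol ether 10 (not isolated)
Conditions: BINOL-derived N-triflyl imidodiphosphorimidate acid (IDPi, 3,3′-aryl = 3,5-(CF3)2C6H3, 3 mol %, enantiomer that gives the required C4 configuration), 4 Å MS, CH2Cl2, −78 °C; then citrate buffer (pH 4), THF, 0 °C
Reagents that add atoms: none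
Why: Proposed new method: the acid is silylated by 6 and the resulting silylium‑type Lewis acid takes the methoxy group from 9, giving a triethylsilylperoxycarbenium ion (C3=O2+–O1SiEt3) paired with the chiral anion; C4 of the 2‑silyloxydiene attacks C3 (first bond), the charge moves through the 1‑silyloxyallyl cation Cx–Cm–C6 to C6, and O1, now tethered on the same face, adds there (second bond) and passes its Et3Si+ on to the next molecule of 9. The closest known reaction types are the Lewis‑acid substitution of peroxyacetals by silyl enol ethers and the [3+2] annulation of silylperoxycarbenium ions with alkenes, in which the carbocation left by C–C bond formation is captured by the silylperoxide oxygen; here that capture is vinylogous, which makes the outcome a formal [3+3] across C4–C5–C6 (topologically a (4+3) annulation of a cyclopentadiene). One ring is closed, the 1,2‑dioxane, by 6‑exo‑trig conjugate addition of O1 to C6, and this creates the 2,3‑dioxabicyclo[3.2.1]octane. C4 is set by the chiral counter‑anion, which shields one face of the ion pair toward the flat achiral diene; C6 follows from C4 because the three‑atom bridge C3–O2–O1 can reach C6 only on the ring face that already carries C3; C3 is set by the compact chair‑like arrangement that places CH2CO2Me equatorial on the nascent dioxane. The step needs attack of the diene at C4 rather than at Cm or C6 (secured by the enol‑ether polarisation), 1,4‑ rather than 1,2‑capture of the cation (the 1,2‑adduct is a peroxyketal that re‑ionises under the conditions, the 1,4‑adduct a stable silyl enol ether), no collapse of that enol ether onto O1 to an epoxide (the Cm–C6–O1–O2 dihedral angle is locked gauche by the bridge), and no reaction of the terminal alkene (far less nucleophilic than a silyloxydiene).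

Step 6
Reactants: 11 methyl 2-[(1S,4S,5S)-5-methyl-1-(oct-7-en-1-yl)-6-oxo-2,3-dioxabicyclo[3.2.1]octan-4-yl]acetate
Product: 12 methyl 2-[(1S,4S,5S)-5-methyl-1-(oct-7-en-1-yl)-7-oxo-2,3,6-trioxabicyclo[3.3.1]nonan-4-yl]acetate
Conditions: Me3SiOOSiMe3, Me3SiOTf (20 mol %), CH2Cl2, −40 → 0 °C
Reagents that add atoms: bis(trimethylsilyl) peroxide, C[Si](C)(C)OO[Si](C)(C)C
Why: Baeyer–Villiger oxidation with a silylated peroxide and a silyl triflate is known to spare C=C bonds, and the fully substituted C4 migrates in preference to the CH2 group with retention, so oxygen arrives on C4 on the face that the carbonyl carbon held.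

Step 7
Reactants: 12 methyl 2-[(1S,4S,5S)-5-methyl-1-(oct-7-en-1-yl)-7-oxo-2,3,6-trioxabicyclo[3.3.1]nonan-4-yl]acetate
Product: 13 [(3S,4S,6S)-4-methyl-6-(oct-7-en-1-yl)peroxylacton-6-yl]acetic acid
Conditions: TsOH·H2O (20 mol %), MeCN–H2O (9:1), 40 °C
Reagents that add atoms: water, O
Why: Acid‑catalysed acyl–oxygen hydrolysis of the strained bridged δ‑lactone frees the C4 hydroxyl, which closes onto the cis CH2CO2Me arm to the γ‑lactone (translactonisation under thermodynamic control); no stereocentre is touched and any C3 epimer cannot close and is removed here.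

Step 8
Reactants: 13 [(3S,4S,6S)-4-methyl-6-(oct-7-en-1-yl)peroxylacton-6-yl]acetic acid
Product: 15 (3S,4S,6S)-4,6-dimethyl-6-(oct-7-en-1-yl)peroxylactone, via thiohydroxamate ester 14 (not isolated)
Conditions: N-hydroxypyridine-2(1H)-thione, DCC, CH2Cl2, 0 °C, dark; Bu3SnH (excess, concentrated), tungsten lamp, 0 °C
Reagents that add atoms: none
Why: In this Barton decarboxylation the primary C6–CH2 radical should be reduced before it attacks O1, because the CH2 group is axial on the dioxane chair and therefore gauche rather than anti to the O1–O2 bond, and tin‑hydride or hydride reductions of β‑peroxyalkyl radicals (deiodination, demercuration) are known; no stereocentre is touched.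

Step 9
Reactants: 16 (2E,4E)-hepta-2,4-dienal
Product: 17 (1E,3E,5E)-1-iodoocta-1,3,5-triene
Conditions: CrCl2, CHI3, THF–dioxane, 0 °C, dark
Reagents that add atoms: iodoform, IC(I)I
Why: Takai olefination of an enal gives the E‑alkenyl iodide and leaves the existing E,E‑diene untouched.

Step 10
Reactants: 15 (3S,4S,6S)-4,6-dimethyl-6-(oct-7-en-1-yl)peroxylactone; 17 (1E,3E,5E)-1-iodoocta-1,3,5-triene
Product: 19 (3S,4S,6S)-6-[(9E,11E,13E)-hexadeca-9,11,13-trien-1-yl]-4,6-dimethylperoxylactone (target), via B-alkyl-9-BBN adduct 18 (not isolated)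
Conditions: 9-BBN-H, THF, 0 °C → rt; 17, Pd(dppf)Cl2 (5 mol %), AsPh3 (10 mol %), Cs2CO3, DMF–H2O, rt, dark
Reagents that add atoms: none
Why: Anti‑Markovnikov hydroboration with 9‑BBN is chemoselective for the terminal alkene over the lactone, the B‑alkyl Suzuki–Miyaura coupling keeps the geometry of the alkenyl iodide, palladium‑catalysed couplings are known to tolerate dialkyl peroxides, and the aqueous medium reprotonates any lactone enolate.

**Compound list**

1 | 8-bromooct-1-ene | C=CCCCCCCBr | starting material
2 | 3-ethoxycyclopent-2-en-1-one | CCOC1=CC(=O)CC1 | starting material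
3 | oct-7-enylmagnesium bromide | C=CCCCCCC[Mg]Br | intermediate
4 | 3-(oct-7-en-1-yl)cyclopent-2-en-1-one | C=CCCCCCCC1=CC(=O)CC1 | intermediate
5 | (±)-5-methyl-3-(oct-7-en-1-yl)cyclopent-2-en-1-one | C=CCCCCCCC1=CC(=O)C(C)C1 | intermediate
6 | trimethyl{[2-methyl-4-(oct-7-en-1-yl)cyclopenta-1,4-dien-1-yl]oxy}silane | C=CCCCCCCC1=CC(O[Si](C)(C)C)=C(C)C1 | intermediate
7 | methyl but-3-enoate | C=CCC(=O)OC | starting material
8 | methyl 3-hydroperoxy-3-methoxypropanoate (racemic) | COC(CC(=O)OC)OO | intermediate
9 | methyl 3-methoxy-3-[(triethylsilyl)peroxy]propanoate (racemic) | CC[Si](CC)(CC)OOC(CC(=O)OC)OC | intermediate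
10 | trimethylsilyl enol ether of 11 (enol C=C between Cm and Cx, same configuration as 11) | C=CCCCCCC[C@]12C[C@](C)(C(O[Si](C)(C)C)=C1)[C@H](CC(=O)OC)OO2 | intermediate
11 | methyl 2-[(1S,4S,5S)-5-methyl-1-(oct-7-en-1-yl)-6-oxo-2,3-dioxabicyclo[3.2.1]octan-4-yl]acetate | C=CCCCCCC[C@]12C[C@](C)(C(=O)C1)[C@H](CC(=O)OC)OO2 | intermediate
12 | methyl 2-[(1S,4S,5S)-5-methyl-1-(oct-7-en-1-yl)-7-oxo-2,3,6-trioxabicyclo[3.3.1]nonan-4-yl]acetate | C=CCCCCCC[C@]12C[C@](C)(OC(=O)C1)[C@H](CC(=O)OC)OO2 | intermediate
13 | [(3S,4S,6S)-4-methyl-6-(oct-7-en-1-yl)peroxylacton-6-yl]acetic acid (CH2CO2H cis, chain trans to the lactone oxygen) | C=CCCCCCC[C@@]1(CC(=O)O)C[C@]2(C)OC(=O)C[C@@H]2OO1 | intermediate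
14 | 2-thioxopyridin-1(2H)-yl ester of 13 | C=CCCCCCC[C@@]1(CC(=O)ON3C=CC=CC3=S)C[C@]2(C)OC(=O)C[C@@H]2OO1 | intermediate
15 | (3S,4S,6S)-4,6-dimethyl-6-(oct-7-en-1-yl)peroxylactone | C=CCCCCCC[C@@]1(C)C[C@]2(C)OC(=O)C[C@@H]2OO1 | intermediate
16 | (2E,4E)-hepta-2,4-dienal | CC/C=C/C=C/C=O | starting material
17 | (1E,3E,5E)-1-iodoocta-1,3,5-triene | CC/C=C/C=C/C=C/I | intermediate
18 | 9-{8-[(3S,4S,6S)-4,6-dimethylperoxylacton-6-yl]octyl}-9-borabicyclo[3.3.1]nonane | C(CCCCCCC[C@@]1(C)C[C@]2(C)OC(=O)C[C@@H]2OO1)B3C4CCCC3CCC4 | intermediate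
19 | (3S,4S,6S)-6-[(9E,11E,13E)-hexadeca-9,11,13-trien-1-yl]-4,6-dimethylperoxylactone | CC/C=C/C=C/C=C/CCCCCCCC[C@@]1(C)C[C@]2(C)OC(=O)C[C@@H]2OO1 | target

Total step count: 10. Longest linear sequence: 8 (steps 1, 2, 3, 5, 6, 7, 8, 10).

**Steps most likely to fail**

**Step 5.**
- What may go wrong: the cascade may stop after the first bond, through loss of the silyl group from the silyloxyallyl cation before O1 arrives. The cation may be held as the 1,2‑adduct. The ion pair may give poor enantiofacial selectivity.
- Fallback (known reaction types, one bond at a time), setting out from 6 and 9: Me3SiOTf‑catalysed Mukaiyama‑type substitution of the peroxyacetal at −78 °C with an early pyridine quench gives methyl 3-[1-methyl-4-(oct-7-en-1-yl)-2-oxocyclopent-3-en-1-yl]-3-[(triethylsilyl)peroxy]propanoate F1. HF·pyridine in THF then frees methyl 3-hydroperoxy-3-[1-methyl-4-(oct-7-en-1-yl)-2-oxocyclopent-3-en-1-yl]propanoate F2. Catalytic Et2NH in CF3CH2OH closes the dioxane by intramolecular oxa‑Michael addition, which is possible only on the face that carries C3.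
- The racemate so obtained consists of 11 and its enantiomer methyl 2-[(1R,4R,5R)-5-methyl-1-(oct-7-en-1-yl)-6-oxo-2,3-dioxabicyclo[3.2.1]octan-4-yl]acetate F3. It is separated by preparative chromatography on a chiral stationary phase, and the route is rejoined at 11.

**Step 8.**
- What may go wrong: the primary radical next to the peroxide carbon may attack O1 (oxirane formation with O–O cleavage) before it is reduced, or tin radicals may attack the O–O bond.
- Fallback, setting out from 13: the alkene is masked so that a thiol, a much faster hydrogen donor than tin hydride but one that adds to terminal alkenes, can be used. Pyridinium tribromide in CH2Cl2 gives [(3S,4S,6S)-6-(7,8-dibromooctyl)-4-methylperoxylacton-6-yl]acetic acid F4. DCC and N‑hydroxypyridine‑2‑thione convert it into its 2-thioxopyridin-1(2H)-yl ester F5. Photolysis with tert‑butyl thiol gives (3S,4S,6S)-6-(7,8-dibromooctyl)-4,6-dimethylperoxylactone F6.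
- NaI in acetone restores the alkene, and the route is rejoined at 15.

**Step 10.**
- What may go wrong: the carbonate base may trigger β‑elimination of the peroxide from the lactone enolate. The borane or zerovalent palladium may attack the O–O bond. The iodotriene may lose its geometry during a slow coupling.
- Fallback (neutral Negishi coupling), setting out from 15: hydrozirconation with Cp2ZrHCl followed by iodinolysis gives (3S,4S,6S)-6-(8-iodooctyl)-4,6-dimethylperoxylactone F7. Zinc insertion (Zn, LiCl, THF) gives {8-[(3S,4S,6S)-4,6-dimethylperoxylacton-6-yl]octyl}zinc iodide F8.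
- Pd(dppf)Cl2‑catalysed coupling of F8 with 17 in THF at rt arrives at 19.

**Further compounds**

F1 | step 5 | methyl 3-[1-methyl-4-(oct-7-en-1-yl)-2-oxocyclopent-3-en-1-yl]-3-[(triethylsilyl)peroxy]propanoate | C=CCCCCCCC1=CC(=O)C(C)(C1)C(CC(=O)OC)OO[Si](CC)(CC)CC
F2 | step 5 | methyl 3-hydroperoxy-3-[1-methyl-4-(oct-7-en-1-yl)-2-oxocyclopent-3-en-1-yl]propanoate | C=CCCCCCCC1=CC(=O)C(C)(C1)C(CC(=O)OC)OO
F3 | step 5 | methyl 2-[(1R,4R,5R)-5-methyl-1-(oct-7-en-1-yl)-6-oxo-2,3-dioxabicyclo[3.2.1]octan-4-yl]acetate | C=CCCCCCC[C@@]12C[C@@](C)(C(=O)C1)[C@@H](CC(=O)OC)OO2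
F4 | step 8 | [(3S,4S,6S)-6-(7,8-dibromooctyl)-4-methylperoxylacton-6-yl]acetic acid | BrCC(Br)CCCCCC[C@@]1(CC(=O)O)C[C@]2(C)OC(=O)C[C@@H]2OO1
F5 | step 8 | 2-thioxopyridin-1(2H)-yl ester of F4 | BrCC(Br)CCCCCC[C@@]1(CC(=O)ON3C=CC=CC3=S)C[C@]2(C)OC(=O)C[C@@H]2OO1
F6 | step 8 | (3S,4S,6S)-6-(7,8-dibromooctyl)-4,6-dimethylperoxylactone | BrCC(Br)CCCCCC[C@@]1(C)C[C@]2(C)OC(=O)C[C@@H]2OO1
F7 | step 10 | (3S,4S,6S)-6-(8-iodooctyl)-4,6-dimethylperoxylactone | ICCCCCCCC[C@@]1(C)C[C@]2(C)OC(=O)C[C@@H]2OO1
F8 | step 10 | {8-[(3S,4S,6S)-4,6-dimethylperoxylacton-6-yl]octyl}zinc iodide | I[Zn]CCCCCCCC[C@@]1(C)C[C@]2(C)OC(=O)C[C@@H]2OO1
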